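Readings and results stem from a simulated flask with made-up constants; the scatter is artificial.

Grey got more reagent than ochre yet holds less target at 15.0 min, 30.4% against 69.0%, so surplus reagent is eating the target.

| setting | ochre | grey | violet | Monday's | Wednesday's |
|---|---|---|---|---|---|
| substrate | 0.050 M | 0.050 M | 0.050 M | 0.050 M | 0.050 M |
| reagent | 0.056 M | 0.093 M | 0.10 M | 0.0750 M | 0.110 M |
| initiator | 0.50 mM | 0.50 mM | 0.50 mM | 0.50 mM | 0.50 mM |
| remark | run made earlier | run made earlier | run made earlier |  |  |
| time |  |  |  | 15 min | 15 min |

| run | time / min | target / % | over-reaction product / % | substrate / % | first chain carrier / % |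
|---|---|---|---|---|---|
| ochre | 3.00 | 55.6 | 13.0 | 30.1 | 0.9 |
| ochre | 6.00 | 66.6 | 20.2 | 14.1 | 0 |
| ochre | 10.0 | 68.5 | 20.2 | 9.6 | 0 |
| ochre | 12.0 | 68.1 | 21.8 | 10.3 | 0 |
| ochre | 15.0 | 69.0 | 21.2 | 9.1 | 0.1 |
| grey | 3.00 | 67.6 | 31.0 | 0 | 0.3 |
| grey | 6.00 | 50.9 | 50.1 | 0.5 | 0 |
| grey | 10.0 | 38.2 | 61.2 | 1.3 | 0 |
| grey | 12.0 | 35.0 | 65.4 | 0 | 0.1 |
| grey | 15.0 | 30.4 | 69.6 | 0 | 0.6 |
| violet | 1.33 | 59.7 | 14.7 | 25.1 | 0 |
| violet | 2.50 | 69.8 | 30.9 | 0 | 0.2 |
| violet | 4.00 | 55.3 | 42.9 | 0 | 0 |
| violet | 8.00 | 36.0 | 62.9 | 0.5 | 0.3 |
| violet | 15.0 | 23.4 | 76.7 | 0 | 1.2 |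

(scatter of a reading: 0.5 percentage points)



- which of these there is most of at the end, counted by the substrate in it, Monday's (substrate / over-reaction product / first chain carrier / target)
- which of these there is most of at the end, counted by the substrate in it, Wednesday's (substrate / over-reaction product / first chain carrier / target)
- final amount of the leader among these, as a percentage of the substrate charged, in Monday's
- final amount of the leader among these, as a percentage of the substrate charged, in Wednesday's

I fold the charges into one number: the reagent ratio, reagent charged over substrate charged, is 1.50 for Monday's and 2.20 for Wednesday's. Target costs one reagent and over-reaction product two. Ochre's end shows this: target plus twice the over-reaction product makes 111% against a ratio of 112%, with 9.1% of the substrate still read, so reagent is ochre's limiting reagent. Hence, at the stop, over-reaction product equals the ratio minus one plus the substrate left: 21.1% for ochre, read as 21.2%.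

At 3.00 min grey's substrate reads 0% and its reagent use, counted from the products, stands at 130% of the substrate charged, less than Monday's ratio, so I expect Monday's substrate to reach zero and its over-reaction product to stop at 50.0%, with target ahead until then. Wednesday's ratio minus one, 120%, exceeds the whole substrate, so it sets no stop before complete over-reaction.

One number isn't enough, though: grey's stop lies at 86.0%, but at 15.0 min it reads 69.6%, so the clock still matters. Wednesday's ratio is higher than violet's, so I expect over-reaction product to lead above violet's 76.7%.

The forecast says target at 54.5% for Monday's and over-reaction product at 84.5% for Wednesday's, and reasons: “Exhaustion would give 50/50, so the target narrowly leads.”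

Monday's gives target at 54.8%, Wednesday's over-reaction product at 84.8%.

    reagent + first chain carrier → target + second chain carrier (k = 1.30 × 10⁵ M⁻¹ s⁻¹)
    reagent + target → over-reaction product (k = 0.0760 M⁻¹ s⁻¹)
    substrate + second chain carrier → by-product + first chain carrier (k = 1.20 × 10⁵ M⁻¹ s⁻¹)
    first chain carrier → ended carrier (k = 2.00 s⁻¹)
    crystals ⇌ by-product, rate k5*(cs5 - [by-product]) while solid is left; crystals form when [by-product] > cs5 (solubility = 24.0 mM, k = 0.400 s⁻¹)
    substrate + initiating radical → capped initiator + first chain carrier (k = 1.60 × 10⁶ M⁻¹ s⁻¹)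
    initiator → 2 initiating radical (k = 2.90 × 10⁻⁴ s⁻¹)
    2 first chain carrier → ended chains (k = 4.40 × 10⁷ M⁻¹ s⁻¹)

Left until 150 min, Monday's holds 0% of its reagent and 50.1% over-reaction product, which is its ratio minus one, 50.0%. A neighbour of Wednesday's charged with 0.085 M of substrate has a ratio of 1.29 and ends with 0.027% of its reagent and 5.6% of its substrate; the ratio minus one plus that substrate is 35.0%, and its over-reaction product stands at 35.2%.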